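**Plan**

- Numbering: ring C1 (C=O), C2=C3, C4, C5 (carbinol), C6; side chain C1' (CH2), C2' (C=O). The retrosynthesis cuts C2=C3 (ring-closing metathesis), unmasks C2'=O from a dithiane, and then cuts C6–C1 and C1'–C2'.
- Enabling feature: C5 is a tertiary carbinol carbon carrying two acylmethyl arms (C6–C1=O in the ring, C1'–C2'=O in the chain) and an allyl-type arm (C4–C3). This is the pattern left when a 2-allyl-2-(chloromethyl)oxirane is opened at both CH2 termini by acyl anion equivalents.
- Fragments: propargyl alcohol gives the 2-allyl allylic alcohol, then the epoxy alcohol, then the chloromethyl epoxide; linoleyl alcohol gives the aldehyde, then the dithiane.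
- Union and ring: the lithiated dithiane, the chloride-to-epoxide relay and lithiated methoxyallene join the chain in one flask. The allene is then hydrolysed to the vinyl ketone, metathesis closes the only ring, and the dithiane is hydrolysed last.
- Stereochemistry: C5 is set by Sharpless epoxidation with D-(−)-diethyl tartrate and none of its bonds is broken afterwards. Both Z alkenes come intact from linoleyl alcohol.

Key step: step 6

Remark: commercial allylmagnesium bromide (ether solution), methoxyallene, D-(−)-diethyl tartrate and linoleyl alcohol of high Z,Z purity are assumed, and the enantiomeric purity reached in step 2 is taken as sufficient for the target.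

**Step 1**
Reactants: 1 propargyl alcohol; 2 allylmagnesium bromide
Product: 3 2-methylidenepent-4-en-1-ol
Conditions: 2 (3 equiv), CuI (10 mol%), Et2O, 0 °C → rt; then aq. NH4Cl
Reagents that add atoms: none
Why: Hydroxyl-directed carbomagnesiation of the propargylic magnesium alkoxide should place the allyl group on the internal alkyne carbon through a five-membered oxamagnesacycle, so protonolysis gives the 2-substituted allylic alcohol; no stereocentre is formed.

**Step 2**
Reactants: 3 2-methylidenepent-4-en-1-ol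
Product: 4 [(2R)-2-(prop-2-en-1-yl)oxiran-2-yl]methanol
Conditions: Ti(OiPr)4 (10 mol%), D-(−)-diethyl tartrate (12 mol%), t-BuOOH (2 equiv, isooctane), 4 Å MS, CH2Cl2, −20 °C; non-aqueous work-up
Reagents that add atoms: tert-butyl hydroperoxide, CC(C)(C)OO
Why: Sharpless asymmetric epoxidation; the titanium tartrate complex binds the allylic hydroxyl and delivers oxygen only to the 1,1-disubstituted allylic alkene (the isolated vinyl group is inert), and the D-(−)-tartrate directs it to the face that gives the R epoxy alcohol.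

**Step 3**
Reactants: 4 [(2R)-2-(prop-2-en-1-yl)oxiran-2-yl]methanol
Product: 5 (2S)-2-(chloromethyl)-2-(prop-2-en-1-yl)oxirane
Conditions: PPh3 (1.3 equiv), CCl4, NaHCO3 (cat.), reflux; isolation by careful distillation (volatile)
Reagents that add atoms: carbon tetrachloride, ClC(Cl)(Cl)Cl
Why: Appel reaction; chloride displaces the alkoxyphosphonium group at the primary carbon under neutral conditions that leave the oxirane intact, and the stereocentre is untouched (the descriptor changes from R to S only because CH2Cl outranks the ring CH2).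

**Step 4**
Reactants: 6 linoleyl alcohol
Product: 7 (9Z,12Z)-octadeca-9,12-dienal
Conditions: Dess–Martin periodinane (1.2 equiv), CH2Cl2, 0 °C → rt, Ar
Reagents that add atoms: none
Why: Dess–Martin oxidation stops at the aldehyde under mild, non-basic conditions that should neither migrate nor isomerise the skipped Z,Z-diene.

**Step 5**
Reactants: 7 (9Z,12Z)-octadeca-9,12-dienal
Product: 8 2-[(8Z,11Z)-heptadeca-8,11-dien-1-yl]-1,3-dithiane
Conditions: HS(CH2)3SH (1.1 equiv), BF3·OEt2 (0.2 equiv), CH2Cl2, −20 → 0 °C, dark, Ar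
Reagents that add atoms: propane-1,3-dithiol, SCCCS
Why: Lewis-acid-catalysed dithioacetalisation of an unhindered aldehyde; low temperature and exclusion of light and oxygen should suppress thiyl-radical addition to, or Z-to-E isomerisation of, the chain alkenes.

**Step 6**
Reactants: 8 2-[(8Z,11Z)-heptadeca-8,11-dien-1-yl]-1,3-dithiane; 5 (2S)-2-(chloromethyl)-2-(prop-2-en-1-yl)oxirane; 9 methoxyallene
Product: 14 (4R)-4-({2-[(8Z,11Z)-heptadeca-8,11-dien-1-yl]-1,3-dithian-2-yl}methyl)-6-methoxyocta-1,6,7-trien-4-ol, via lithiated dithiane 10 (not isolated), via chlorohydrin lithium alkoxide 11 (not isolated), via relay epoxide 12 (not isolated), via 1-lithio-1-methoxyallene 13 (not isolated)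
Conditions: 8, n-BuLi (1.0 equiv), THF, −30 °C, 2 h; DMPU, 5 (1.0 equiv), −78 → −25 °C; 0 °C → rt (closure to 12); 13 (3 equiv, from 9 and n-BuLi, THF, −40 °C, second flask) by cannula at −78 °C, → 0 °C; H2O quench; Et3N-deactivated silica
Reagents that add atoms: none
Why: n-BuLi removes the sulfur-acidified C2–H of 8, and carbanion 10 attacks the strained, unsubstituted oxirane carbon of 5 by SN2 (C1'–C2' bond) to give the tertiary alkoxide 11. On warming, 11 displaces the neighbouring chloride by 3-exo-tet closure to the relay epoxide 12, which the α-carbon of 13 opens at its CH2 terminus (C6–C1 bond); no ring of the target is formed, the only closure being this transient oxirane. The closest known reaction type is the multicomponent coupling of 2-lithio-1,3-dithianes with epichlorohydrin followed by a second organolithium, combined with the opening of epoxides by lithiated alkoxyallenes. No stereocentre is created: all four bonds of the quaternary carbon (future C5) stay intact, so its configuration is that of step 2, provided the first nucleophile attacks the oxirane methylene and not CH2Cl (which would lead to the enantiomeric relay epoxide); ring strain against a sluggish neopentyl-type chloride should secure this. Because 11 closes only on warming, 12 appears after 10 has been consumed, which prevents a second dithiane addition. Metalation of the dithiane C–H in preference to the doubly allylic CH2 of the chain is expected from one equivalent of n-BuLi at −30 °C without activating additives, and 13 should react through its α-carbon as lithiated alkoxyallenes do with epoxides.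

**Step 7**
Reactants: 14 (4R)-4-({2-[(8Z,11Z)-heptadeca-8,11-dien-1-yl]-1,3-dithian-2-yl}methyl)-6-methoxyocta-1,6,7-trien-4-ol
Product: 15 (5R)-5-({2-[(8Z,11Z)-heptadeca-8,11-dien-1-yl]-1,3-dithian-2-yl}methyl)-5-hydroxyocta-1,7-dien-3-one
Conditions: 0.5 M aq. H2SO4, THF, 0 °C, about 20 min; NaHCO3 quench; used at once
Reagents that add atoms: water, O
Why: Acid-catalysed hydrolysis of the allenyl enol ether; protonation at the central allene carbon gives a methoxy-stabilised allyl cation, water adds at the oxygen-bearing carbon and loss of methanol unveils the vinyl ketone, while dithiane, tertiary alcohol and skipped diene should tolerate brief cold dilute acid.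

**Step 8**
Reactants: 15 (5R)-5-({2-[(8Z,11Z)-heptadeca-8,11-dien-1-yl]-1,3-dithian-2-yl}methyl)-5-hydroxyocta-1,7-dien-3-one
Product: 16 (5R)-5-({2-[(8Z,11Z)-heptadeca-8,11-dien-1-yl]-1,3-dithian-2-yl}methyl)-5-hydroxycyclohex-2-en-1-one
Conditions: second-generation Grubbs catalyst (H2IMes)(PCy3)Cl2Ru=CHPh (5 mol%), CH2Cl2 (0.005 M), 40 °C, Ar sparge; ethyl vinyl ether quench
Reagents that add atoms: none
Why: Ring-closing metathesis; the carbene loads on the terminal allyl alkene and closes onto the vinyl ketone to form the six-membered enone (C2=C3) with loss of ethene, dithioacetals being tolerated by this catalyst and the internal Z alkenes reacting far more slowly than the intramolecular closure at high dilution.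

**Step 9**
Reactants: 16 (5R)-5-({2-[(8Z,11Z)-heptadeca-8,11-dien-1-yl]-1,3-dithian-2-yl}methyl)-5-hydroxycyclohex-2-en-1-one
Product: 17 (5S)-5-hydroxy-5-[(10Z,13Z)-2-oxononadeca-10,13-dien-1-yl]cyclohex-2-en-1-one (target)
Conditions: MeI (20 equiv), CaCO3 (5 equiv), MeCN/H2O 9:1, 40 °C
Reagents that add atoms: water, O
Why: Alkylative dithiane hydrolysis; S-methylation makes sulfur a leaving group, water captures the thionium ion and a second S-methylation releases the C2' ketone, and the carbonate-buffered, near-neutral medium should spare the β-hydroxy enone (no dehydration or retro-aldol) and the Z,Z-diene; C5 is unchanged (the descriptor becomes S only through the change in substituent priorities).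

**Compound list**

1 | propargyl alcohol (prop-2-yn-1-ol) | C#CCO | starting material
2 | allylmagnesium bromide (prop-2-en-1-ylmagnesium bromide) | C=CC[Mg]Br | starting material
3 | 2-methylidenepent-4-en-1-ol | C=CCC(=C)CO | intermediate
4 | [(2R)-2-(prop-2-en-1-yl)oxiran-2-yl]methanol | OC[C@]1(CC=C)CO1 | intermediate
5 | (2S)-2-(chloromethyl)-2-(prop-2-en-1-yl)oxirane | ClC[C@]1(CC=C)CO1 | intermediate
6 | linoleyl alcohol, (9Z,12Z)-octadeca-9,12-dien-1-ol | CCCCC/C=C\C/C=C\CCCCCCCCO | starting material
7 | (9Z,12Z)-octadeca-9,12-dienal | CCCCC/C=C\C/C=C\CCCCCCCC=O | intermediate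
8 | 2-[(8Z,11Z)-heptadeca-8,11-dien-1-yl]-1,3-dithiane | CCCCC/C=C\C/C=C\CCCCCCCC1SCCCS1 | intermediate
9 | methoxyallene (1-methoxypropa-1,2-diene) | COC=C=C | starting material
10 | 2-lithio-2-[(8Z,11Z)-heptadeca-8,11-dien-1-yl]-1,3-dithiane | CCCCC/C=C\C/C=C\CCCCCCCC1([Li])SCCCS1 | intermediate (not isolated)
11 | lithium (2S)-1-chloro-2-({2-[(8Z,11Z)-heptadeca-8,11-dien-1-yl]-1,3-dithian-2-yl}methyl)pent-4-en-2-olate | CCCCC/C=C\C/C=C\CCCCCCCC1(SCCCS1)C[C@@](CCl)(O[Li])CC=C | intermediate (not isolated)
12 | (2S)-2-({2-[(8Z,11Z)-heptadeca-8,11-dien-1-yl]-1,3-dithian-2-yl}methyl)-2-(prop-2-en-1-yl)oxirane | CCCCC/C=C\C/C=C\CCCCCCCC1(SCCCS1)C[C@@]2(CC=C)CO2 | intermediate (not isolated)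
13 | 1-lithio-1-methoxypropa-1,2-diene | COC([Li])=C=C | intermediate (not isolated)
14 | (4R)-4-({2-[(8Z,11Z)-heptadeca-8,11-dien-1-yl]-1,3-dithian-2-yl}methyl)-6-methoxyocta-1,6,7-trien-4-ol | CCCCC/C=C\C/C=C\CCCCCCCC1(SCCCS1)C[C@@](CC(OC)=C=C)(O)CC=C | intermediate
15 | (5R)-5-({2-[(8Z,11Z)-heptadeca-8,11-dien-1-yl]-1,3-dithian-2-yl}methyl)-5-hydroxyocta-1,7-dien-3-one | CCCCC/C=C\C/C=C\CCCCCCCC1(SCCCS1)C[C@@](CC(=O)C=C)(O)CC=C | intermediate
16 | (5R)-5-({2-[(8Z,11Z)-heptadeca-8,11-dien-1-yl]-1,3-dithian-2-yl}methyl)-5-hydroxycyclohex-2-en-1-one | CCCCC/C=C\C/C=C\CCCCCCCC1(SCCCS1)C[C@@]2(O)CC=CC(=O)C2 | intermediate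
17 | (5S)-5-hydroxy-5-[(10Z,13Z)-2-oxononadeca-10,13-dien-1-yl]cyclohex-2-en-1-one | CCCCC/C=C\C/C=C\CCCCCCCC(=O)C[C@@]1(O)CC=CC(=O)C1 | target

**Step count and risks**

Total steps: 9. Longest linear sequence: 7 steps (1, 2, 3, 6, 7, 8, 9, from propargyl alcohol); the dithiane branch (steps 4 and 5) joins at step 6.

Steps most likely to fail:

1. Step 6. The alkyllithium may abstract a doubly allylic proton of the skipped diene in competition with the dithiane C–H, which would scramble the diene. The second opening, at a neopentyl-type epoxide carbon, may also be slow enough for base-induced isomerisation of the relay epoxide to compete.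
 Fallback (leaves the route at 5 and 9, rejoins at 14): the diene is kept away from alkyllithium and built last by a Wittig reaction. Commercial 8-bromooctan-1-ol is silylated (TBSCl, imidazole, DMF) to tert-butyl[(8-bromooctyl)oxy]dimethylsilane F1. F1 alkylates 2-lithio-1,3-dithiane (commercial 1,3-dithiane, n-BuLi, THF, −30 °C) to give tert-butyl{[8-(1,3-dithian-2-yl)octyl]oxy}dimethylsilane F2. Lithiated F2 is taken through the same relay with 5, by way of the non-isolated (2S)-2-{[2-(8-{[tert-butyl(dimethyl)silyl]oxy}octyl)-1,3-dithian-2-yl]methyl}-2-(prop-2-en-1-yl)oxirane F3, and then with lithiated 9, to the silyl ether (4R)-4-{[2-(8-{[tert-butyl(dimethyl)silyl]oxy}octyl)-1,3-dithian-2-yl]methyl}-6-methoxyocta-1,6,7-trien-4-ol F4. TBAF in THF should give the diol (4R)-4-{[2-(8-hydroxyoctyl)-1,3-dithian-2-yl]methyl}-6-methoxyocta-1,6,7-trien-4-ol F5. Parikh–Doering oxidation (SO3·pyridine, DMSO, iPr2NEt, CH2Cl2, 0 °C, chosen because it spares the dithiane) should give the aldehyde 8-(2-{[(2R)-2-hydroxy-4-methoxy-2-(prop-2-en-1-yl)hexa-4,5-dien-1-yl]}-1,3-dithian-2-yl)octanal F6. For the olefination, commercial (3Z)-non-3-en-1-ol is converted (CBr4, PPh3) into (3Z)-1-bromonon-3-ene F7 and then (PPh3, MeCN, reflux) into [(3Z)-non-3-en-1-yl]triphenylphosphonium bromide F8. Its ylide (NaHMDS, THF, −78 °C, in excess to allow for the free hydroxyl) should convert F6 into 14 by a Z-selective Wittig reaction.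

2. Step 8. Sulfur coordination may retard the ruthenium carbene, and prolonged heating would then allow secondary metathesis or Z-to-E isomerisation at the chain alkenes.
 Fallback (leaves at 15, rejoins at 17): sulfur is removed before the metathesis. MeI in large excess with CaCO3 in MeCN/H2O at rt should convert 15 into the sulfur-free dienedione (5S,15Z,18Z)-5-hydroxy-5-(prop-2-en-1-yl)tetracosa-1,15,18-triene-3,7-dione F9; the excess MeI caps liberated sulfur as the bis(methyl sulfide) so that it cannot add to the vinyl ketone. Second-generation Grubbs catalyst at low loading and rt should then close F9 directly to 17.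

3. Step 7. Under acid the tertiary hydroxyl may add in a 6-endo sense to the newly formed vinyl ketone (or to the allyl cation that precedes it) and give a tetrahydropyranone, and the vinyl ketone may oligomerise on concentration.
 Fallback (leaves at 14, rejoins at 16): the hydroxyl is capped before the acid step. 1-(Trimethylsilyl)imidazole in CH2Cl2 should give {[(4R)-4-({2-[(8Z,11Z)-heptadeca-8,11-dien-1-yl]-1,3-dithian-2-yl}methyl)-6-methoxyocta-1,6,7-trien-4-yl]oxy}trimethylsilane F10. Buffered hydrolysis of the allenyl ether (PPTS, wet THF, 0 °C) should give (5R)-5-({2-[(8Z,11Z)-heptadeca-8,11-dien-1-yl]-1,3-dithian-2-yl}methyl)-5-[(trimethylsilyl)oxy]octa-1,7-dien-3-one F11, which cannot cyclise through oxygen. Metathesis as in step 8 should give (5R)-5-({2-[(8Z,11Z)-heptadeca-8,11-dien-1-yl]-1,3-dithian-2-yl}methyl)-5-[(trimethylsilyl)oxy]cyclohex-2-en-1-one F12, and HF·pyridine buffered with pyridine in THF at 0 °C should release 16.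

**Further compounds**

F1 | step 6 | tert-butyl[(8-bromooctyl)oxy]dimethylsilane | CC(C)(C)[Si](C)(C)OCCCCCCCCBr
F2 | step 6 | tert-butyl{[8-(1,3-dithian-2-yl)octyl]oxy}dimethylsilane | CC(C)(C)[Si](C)(C)OCCCCCCCCC1SCCCS1
F3 | step 6 | (2S)-2-{[2-(8-{[tert-butyl(dimethyl)silyl]oxy}octyl)-1,3-dithian-2-yl]methyl}-2-(prop-2-en-1-yl)oxirane (not isolated) | CC(C)(C)[Si](C)(C)OCCCCCCCCC1(SCCCS1)C[C@@]2(CC=C)CO2
F4 | step 6 | (4R)-4-{[2-(8-{[tert-butyl(dimethyl)silyl]oxy}octyl)-1,3-dithian-2-yl]methyl}-6-methoxyocta-1,6,7-trien-4-ol | CC(C)(C)[Si](C)(C)OCCCCCCCCC1(SCCCS1)C[C@@](CC(OC)=C=C)(O)CC=C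
F5 | step 6 | (4R)-4-{[2-(8-hydroxyoctyl)-1,3-dithian-2-yl]methyl}-6-methoxyocta-1,6,7-trien-4-ol | OCCCCCCCCC1(SCCCS1)C[C@@](CC(OC)=C=C)(O)CC=C
F6 | step 6 | 8-(2-{[(2R)-2-hydroxy-4-methoxy-2-(prop-2-en-1-yl)hexa-4,5-dien-1-yl]}-1,3-dithian-2-yl)octanal | O=CCCCCCCCC1(SCCCS1)C[C@@](CC(OC)=C=C)(O)CC=C
F7 | step 6 | (3Z)-1-bromonon-3-ene | CCCCC/C=C\CCBr
F8 | step 6 | [(3Z)-non-3-en-1-yl]triphenylphosphonium bromide | CCCCC/C=C\CC[P+](c1ccccc1)(c1ccccc1)c1ccccc1.[Br-]
F9 | step 8 | (5S,15Z,18Z)-5-hydroxy-5-(prop-2-en-1-yl)tetracosa-1,15,18-triene-3,7-dione | CCCCC/C=C\C/C=C\CCCCCCCC(=O)C[C@@](CC(=O)C=C)(O)CC=C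
F10 | step 7 | {[(4R)-4-({2-[(8Z,11Z)-heptadeca-8,11-dien-1-yl]-1,3-dithian-2-yl}methyl)-6-methoxyocta-1,6,7-trien-4-yl]oxy}trimethylsilane | CCCCC/C=C\C/C=C\CCCCCCCC1(SCCCS1)C[C@@](CC(OC)=C=C)(O[Si](C)(C)C)CC=C
F11 | step 7 | (5R)-5-({2-[(8Z,11Z)-heptadeca-8,11-dien-1-yl]-1,3-dithian-2-yl}methyl)-5-[(trimethylsilyl)oxy]octa-1,7-dien-3-one | CCCCC/C=C\C/C=C\CCCCCCCC1(SCCCS1)C[C@@](CC(=O)C=C)(O[Si](C)(C)C)CC=C
F12 | step 7 | (5R)-5-({2-[(8Z,11Z)-heptadeca-8,11-dien-1-yl]-1,3-dithian-2-yl}methyl)-5-[(trimethylsilyl)oxy]cyclohex-2-en-1-one | CCCCC/C=C\C/C=C\CCCCCCCC1(SCCCS1)C[C@@]2(O[Si](C)(C)C)CC=CC(=O)C2
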